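Ring B of the target (C1 carries the CH2 bridge, C4 the OH, C3 and C5 the bromines) has a mirror plane through C1 and C4. Its carbons C3–C2–C1–C6–C5 therefore form a 3-substituted pentadienyl unit, and C4 with its oxygen can come from carbon monoxide. The route disconnects the C3–C4 and C4–C5 bonds: a palladium-catalysed carbonylative [5+1] benzannulation turns a bis-allylic acetate into the aryl acetate of ring B in one operation. That acetate is the acetylated divinyl carbinol from a 4-methoxyphenylacetic ester and vinylmagnesium bromide. Ring A travels halogen-free as its methyl ether; the acetate/methyl ether difference then places two bromines on ring B and one on ring A.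

Key step: step 3

Remark: the target is achiral, so no stereocentre has to be set. Metal alkoxides and boron aryloxides that are merely hydrolysed on aqueous work-up are treated as the work-up form of the product and carry no number of their own.

Step 1
Reactants: 1 methyl 4-methoxyphenylacetate; 2 vinylmagnesium bromide
Product: 4 3-[(4-methoxyphenyl)methyl]penta-1,4-dien-3-ol, via vinyl ketone 3 (not isolated)
Conditions: CeCl3 (anhydrous, 3 equiv), vinylmagnesium bromide (3 equiv), THF, −78 °C; then 1, −78 → 0 °C; aq NH4Cl
Reagents that add atoms: vinylmagnesium bromide, C=C[Mg]Br
Why: Double addition of a vinyl organometallic to an ester, run through vinylcerium dichloride made in the flask from the Grignard reagent and CeCl3: the first addition and loss of methoxide give vinyl ketone 3, which should take the second vinyl group by 1,2-addition because the weakly basic, oxophilic cerium reagent suppresses enolisation and conjugate addition; the carbinol carbon carries two identical vinyl groups, so no stereocentre arises.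

Step 2
Reactants: 4 3-[(4-methoxyphenyl)methyl]penta-1,4-dien-3-ol
Product: 5 3-[(4-methoxyphenyl)methyl]penta-1,4-dien-3-yl acetate
Conditions: Ac2O, Et3N, DMAP (cat.), CH2Cl2, rt
Reagents that add atoms: acetic anhydride, CC(=O)OC(C)=O
Why: DMAP-catalysed acylation (Steglich-type acyl transfer through the N-acetylpyridinium ion) should acetylate the hindered tertiary alcohol under basic conditions that do not ionise the bis-allylic C–O bond, so neither allylic transposition nor dehydration is expected.

Step 3
Reactants: 5 3-[(4-methoxyphenyl)methyl]penta-1,4-dien-3-yl acetate; 6 carbon monoxide
Product: 10 4-[(4-methoxyphenyl)methyl]phenyl acetate, via dienylketene 7 (not isolated), via cyclohexadienone 8 (not isolated), via phenol 9 (not isolated)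
Conditions: PdCl2(PPh3)2 (3 mol %), CO (60 atm), Ac2O (2 equiv), Et3N (2 equiv), toluene, 140 °C, autoclave
Reagents that add atoms: carbon monoxide, [C-]#[O+]; acetic anhydride, CC(=O)OC(C)=O
Why: Zerovalent palladium formed in situ from PdCl2(PPh3)2 should ionise the bis-allylic C–O bond of 5 to an η3-pentadienylpalladium acetate, CO should insert at one of the two equivalent unsubstituted termini to give a 3,5-dienoyl palladium species, and base-assisted loss of a palladium hydride should release dienylketene 7. Ring B is then closed by a thermal disrotatory 6π-electrocyclisation in which the ketene carbon bonds to the CH2 terminus of the far vinyl group, giving dienone 8, which tautomerises to phenol 9 and is O-acetylated by Ac2O/Et3N, so that the C3–C4 and C4–C5 bonds of ring B arrive together with the C4 oxygen. The closest known reaction type is the palladium-catalysed cyclocarbonylation of pentadienyl acetates to phenyl acetates under CO pressure with Ac2O and Et3N, the dienyl counterpart of the cyclocarbonylation of cinnamyl acetates to 1-naphthyl acetates. No stereocentre is formed; the only geometric requirement is the Z arrangement of ketene and vinyl across the central alkene of 7, which η3/η1 equilibration of the pentadienylpalladium species can supply because the substituted allyl carbon bears both the vinyl and the benzyl group. The selectivity needed is CO insertion over β-hydride elimination from the benzylic CH2 (which would give a cross-conjugated triene); high CO pressure should secure it, the mirror symmetry of the pentadienyl unit removes any regiochemical question, and ring A, having no C–halogen bond and only a robust methyl ether, stays out of the palladium cycle. Acetate is kept as the leaving group because, unlike a carbonate, it liberates no alkoxide that could intercept the acylpalladium species as an open-chain ester.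

Step 4
Reactants: 10 4-[(4-methoxyphenyl)methyl]phenyl acetate
Product: 9 4-[(4-methoxyphenyl)methyl]phenol
Conditions: K2CO3 (cat.), MeOH, rt
Reagents that add atoms: none
Why: Base-catalysed transesterification (methanolysis) of an aryl acetate should be fast because phenoxide is a good leaving group, while the methyl ether and the diarylmethane CH2 are untouched.

Step 5
Reactants: 9 4-[(4-methoxyphenyl)methyl]phenol
Product: 11 2,6-dibromo-4-[(3-bromo-4-methoxyphenyl)methyl]phenol
Conditions: Br2 (3.0 equiv), AcOH, 15 °C → rt, dark; then aq Na2S2O3
Reagents that add atoms: bromine, BrBr
Why: Electrophilic aromatic substitution (bromination): with both para positions blocked by the CH2 bridge, the free phenol of ring B should take bromine at C3 and C5, both ortho to OH, and the anisole ring A one bromine ortho to OMe, after which ring A is deactivated and a further ortho bromination would twist the methoxy group out of conjugation.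

Step 6
Reactants: 11 2,6-dibromo-4-[(3-bromo-4-methoxyphenyl)methyl]phenol
Product: 12 2,6-dibromo-4-[(3-bromo-4-hydroxyphenyl)methyl]phenol
Conditions: BBr3 (3 equiv), CH2Cl2, −78 °C → rt; then H2O
Reagents that add atoms: none
Why: Lewis acid-mediated aryl methyl ether cleavage: BBr3 binds the methoxy oxygen, bromide removes the methyl group by SN2 as bromomethane, and aqueous work-up hydrolyses the boron aryloxides to the two free phenols, leaving the three C–Br bonds and the CH2 bridge intact.

Compound list
1 | methyl 4-methoxyphenylacetate | COC(=O)Cc1ccc(OC)cc1 | starting material
2 | vinylmagnesium bromide | C=C[Mg]Br | starting material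
3 | 1-(4-methoxyphenyl)but-3-en-2-one (vinyl ketone) | C=CC(=O)Cc1ccc(OC)cc1 | intermediate
4 | 3-[(4-methoxyphenyl)methyl]penta-1,4-dien-3-ol | C=CC(O)(C=C)Cc1ccc(OC)cc1 | intermediate
5 | 3-[(4-methoxyphenyl)methyl]penta-1,4-dien-3-yl acetate | CC(=O)OC(Cc1ccc(OC)cc1)(C=C)C=C | intermediate
6 | carbon monoxide | [C-]#[O+] | starting material
7 | (3Z)-4-[(4-methoxyphenyl)methyl]hexa-1,3,5-trien-1-one (dienylketene; ketene and vinyl cis across the central alkene) | O=C=C/C=C(/Cc1ccc(OC)cc1)C=C | intermediate
8 | 4-[(4-methoxyphenyl)methyl]cyclohexa-2,4-dien-1-one | O=C1C=CC(Cc2ccc(OC)cc2)=CC1 | intermediate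
9 | 4-[(4-methoxyphenyl)methyl]phenol | Oc1ccc(Cc2ccc(OC)cc2)cc1 | intermediate
10 | 4-[(4-methoxyphenyl)methyl]phenyl acetate | CC(=O)Oc1ccc(Cc2ccc(OC)cc2)cc1 | intermediate
11 | 2,6-dibromo-4-[(3-bromo-4-methoxyphenyl)methyl]phenol | COc1ccc(Cc2cc(Br)c(O)c(Br)c2)cc1Br | intermediate
12 | 2,6-dibromo-4-[(3-bromo-4-hydroxyphenyl)methyl]phenol | Oc1ccc(Cc2cc(Br)c(O)c(Br)c2)cc1Br | target

Total step count: 6. Longest linear sequence: 6 steps (1 → 4 → 5 → 10 → 9 → 11 → 12).

The three steps most likely to fail, riskiest first:

The carbonylative annulation of step 3 carries the greatest risk. β-Hydride elimination from the benzylic CH2 of the pentadienylpalladium intermediate, or purely thermal loss of acetic acid from the tertiary acetate, may outpace CO insertion. The dienoyl intermediate may also fail to reach the cis geometry needed for ring closure, so that open-chain material accumulates and ring B is not formed. The fallback gives up ring construction and joins two preformed rings by a Negishi coupling: purchased 4-methoxybenzylzinc chloride F1 and purchased 4-bromophenyl acetate F2 are coupled with Pd(PPh3)4 (cat.) in THF at 60 °C. This fallback builds on none of compounds 1 to 5; it sets out from the two purchased materials and returns to the route at compound 10. The organozinc reagent tolerates the aryl ester, and a benzyl group on palladium has no β-hydrogen to lose.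

Second comes step 1. The vinyl organometallic may enolise the arylacetate or vinyl ketone 3, and methoxide or a second vinyl group may add in conjugate fashion to 3, diverting material from the double 1,2-addition. The fallback sets out from compound 1 and uses the far less basic ethynylmagnesium bromide F3 in THF at 0 °C (2.5 equiv), which should add twice to give 3-[(4-methoxyphenyl)methyl]penta-1,4-diyn-3-ol F4. Semihydrogenation of both terminal alkynes with H2 (1 atm) over Pd/CaCO3 poisoned with Pb(OAc)2 and quinoline in EtOAc then returns to the route at compound 4.

Third comes step 5. Control of site and stoichiometry may be lost through a further bromination of ring A, incomplete bromination of ring B, or ipso attack at C1 of ring B with loss of the 4-methoxybenzyl group. The fallback separates the two rings in time and sets out from compound 10. NBS (1 equiv) in MeCN at rt should brominate only ring A, ring B being deactivated as its acetate, to give 4-[(3-bromo-4-methoxyphenyl)methyl]phenyl acetate F5. Methanolysis with K2CO3 (cat.) in MeOH gives 4-[(3-bromo-4-methoxyphenyl)methyl]phenol F6. NBS (2 equiv) with catalytic i-Pr2NH in CH2Cl2 at 0 °C then places both ortho bromines on ring B, returning to the route at compound 11; step 4 is not needed on this path.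

Further compounds
F1 | step 3 | 4-methoxybenzylzinc chloride | COc1ccc(C[Zn]Cl)cc1
F2 | step 3 | 4-bromophenyl acetate | CC(=O)Oc1ccc(Br)cc1
F3 | step 1 | ethynylmagnesium bromide | C#C[Mg]Br
F4 | step 1 | 3-[(4-methoxyphenyl)methyl]penta-1,4-diyn-3-ol | C#CC(O)(C#C)Cc1ccc(OC)cc1
F5 | step 5 | 4-[(3-bromo-4-methoxyphenyl)methyl]phenyl acetate | CC(=O)Oc1ccc(Cc2ccc(OC)c(Br)c2)cc1
F6 | step 5 | 4-[(3-bromo-4-methoxyphenyl)methyl]phenol | Oc1ccc(Cc2ccc(OC)c(Br)c2)cc1
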